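**Compound numbering.** Compounds 1–41 are numbered in the order in which they first appear in the steps and carry the same numbers throughout.

## Analysis of the target

Compound 41 is a resveratrol trimer (C42H32O9) built from two 2,3-diaryl-2,3-dihydrobenzofurans. Dihydrobenzofuran 1 (O1, C2, C3, fused to ring A) and dihydrobenzofuran 2 (O1′, C2′, C3′, fused to ring B) are joined by the C3–C5′ bond, and ring A carries a (Z)-4-hydroxystyryl group at C4. The four stereocentres are (2S,3S) and (2′R,3′R). Within each ring the two aryl groups are trans, but the two pairs lie on either side of ring B and cannot control each other, so each pair needs its own source of absolute configuration. Both C2 and C2′ carry a 4-oxyphenyl group, so the C2–O bonds ionise under acid. This allows a cis isomer to be corrected at C2 but also threatens ring opening, whereas the diaryl methines C3 and C3′ cannot be corrected once set. The free phenols are oxidation-sensitive and the Z-stilbene isomerises or cyclises onto its electron-rich neighbours under acid or light, so the alkene has to be made last. The hard parts are the two vicinal arrays, in which the groups to be told apart at C3 and C3′ are aryl rings of similar size, and the placing of nine oxygens on five rings. The strategy rests on ring B, a 2,3-dihydrobenzofuran-7-ol with O1′ on C7a′, a hydroxyl on the neighbouring C7′, C–H at C4′ and C6′, and its only carbon substituent at C5′. This is the pattern that results when a 2-furyl group and an ethynyl ether, tethered through C3′–C2′–O1′, are isomerised into a benzene ring.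

## Retrosynthetic reasoning

**Z-alkene.** 41 is cut back to the diarylalkyne 40. The alkene is formed last by semi-hydrogenation, because a Z-stilbene flanked by phenols would not survive the Lewis acid needed to free them; syn-addition to the alkyne fixes the geometry without an olefination that could give E/Z mixtures.

**Phenols and the C4–C(sp) bond.** 40 comes from the heptamethyl ether 39, and 39 from the triflate 37 and the alkyne 38. C4 of ring A is meta to both ring A oxygens and cannot be reached by electrophilic substitution, so it is carried as an oxygen (phenol 36) and converted to carbon by cross-coupling.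

**C2–C3 of dihydrobenzofuran 1.** 36 is traced to the cis isomer 35, and 35 to the diazo compound 34 (from hydrazone 33 and ketone 32). The C2–C3 bond is cut rather than C2–O, because a carbenoid at C3 that inserts into the neighbouring O–CH2–aryl bond is controlled by a chiral catalyst and does not depend on the remote C2′ and C3′ centres. The forward step must set C3; C2 can afterwards be equilibrated to trans through reversible C2–O ionisation, and the same acid frees the C4 phenol.

**C3–C3a.** 32 comes from the carbinol 31, made from the aldehyde 25 and the arylmagnesium 30 derived from iodide 29. Ring A is brought in symmetrically substituted (29, from 26 via 27 with 28), so that either ortho oxygen can become O1 while the other becomes the C4 oxygen; this removes any regiochemical question on ring A.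

**C5′ handle.** 25 is reached from the key-step product 22 through 23 and 24 by methylation of the lone phenol, desilylation and oxidation.

**Ring B and the dihydrofuran ring (key disconnection).** 22 is cut at C7a′–C3a′ and C7′–C6′ to the ethynyl ether 21. The cut is made here because it turns ring B into a furan plus two alkyne carbons, needs no ortho-disubstituted aryl halide, and delivers the 7′-hydroxyl as the only free phenol. The forward isomerisation must put the hydroxyl at C7′ and leave the two tether stereocentres untouched.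

**Ynol ether.** 21 comes from the alcohol 17 and trichloroethene 18 (through 19 and 20) without breaking the C–O bond of the carbinol carbon.

**The acyclic array.** 17 is traced through 16, 13, 11 and 8 to the boronic ester 6 (from 4 and 5), the furyllithium 9 (from 3) and the Grignard reagent 14. The C–aryl, C–C and C–furyl bonds are made one at a time on boron. Reduction of the corresponding triaryl ketone under dynamic resolution was not chosen: it would require a catalyst to tell a 2-furyl from a 3,5-dimethoxyphenyl group on the α-carbon, and a sterically controlled transition state with the larger aryl anti to hydride leads to the cis-forming epimer. In the boron sequence each centre is set by the diol and by inversion at carbon, so no such discrimination is needed.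

**Furan building block.** 3 comes from the ester 1 through alcohol 2; the bromine marks the furan carbon that becomes C3a′ and the ester carbon becomes the C5′ substituent.

## Alternatives that were turned down

**Alternative 1:** The C2′–aryl and C3′–C3a′ bonds are cut together. In the forward direction the aryllithium A4 adds to the boron of the (E)-styryl boronic ester A3, and under palladium catalysis with a chiral ferrocenyl diphosphine the ring B aryl bromide A2 triggers a 1,2-shift of the anisyl group from boron to C2′ while ring B adds anti at C3′, giving the boronic ester A1. In its favour, one catalytic stereospecific step sets both centres of dihydrobenzofuran 2, and ring B arrives with all its oxygens in place. On step count to the C2′/C3′ array it is stronger than the four-operation boronate homologation used here. Against it, β-aryl alkenyl boronates are the weak substrate class for this metallate shift, since direct cross-coupling of the ate complex competes, and A2 is ortho-substituted at the reacting carbon. A1 also still needs oxidation, unmasking of the phenol and a separate C2′–O ring closure. The chosen strategy gives in exchange the simultaneous formation of ring B and the dihydrofuran ring in an isomerisation that loses no atoms, with no aryl halide and with the 7′-hydroxyl differentiated by the mechanism.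

**Alternative 2:** The C3–C3a bond of dihydrobenzofuran 1 is cut back to the flavanone A6, a protected (S)-naringenin. In the forward direction a trivalent iodine oxidant in an acidic orthoester medium makes ring A migrate from the carbonyl carbon to C3, contracting the pyranone to the trans ester A5. In its favour, A6 comes from the chiral pool with C2, the 4-oxyphenyl group and both ring A oxygens present, and the trans pair is set by the substrate. On the stereochemistry of dihydrobenzofuran 1 this is simpler than the catalyst-controlled insertion used here. Against it for this target, C3 of A5 carries an ester carbon where the target needs the C3–C5′ aryl bond. Ring B would have to be grown from that carbon or the ester exchanged for an aryl group at an epimerisable centre next to a leaving oxygen. The flavanone can also racemise through its chalcone, and nothing in the step addresses ring B or dihydrobenzofuran 2. The chosen strategy builds exactly that part, ring B with its 7′-hydroxyl, and attaches C3 to C5′ directly through the aldehyde carbon.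

**Alternative 3:** Ring A is cut into three alkynes. In the forward direction the diyne A8 (an ethynyl ether and a Z-enyne joined through O1–C2–C3) and ethoxyethyne A9 combine on a cationic monovalent rhodium–bisphosphine catalyst, forming C3a–C7a, C4–C5 and C6–C7 to give A7. In its favour it is highly convergent: ring A and the dihydrofuran ring close at once, the Z-styryl group is already in place, and no triflation, coupling or semi-hydrogenation is needed. On convergence for ring A it is stronger than the route chosen here. Against it, the position of the ethoxy group depends on the orientation of an intermolecular partner, the Z-enyne can isomerise or enter the cycloaddition, and A8 carries a propargylic diaryl-type centre at C3 that is prone to allene formation. A8 also presupposes a finished dihydrobenzofuran 2 and combines the lability of an ynol ether with a late, expensive substrate. The chosen strategy performs its arene construction early, on a small substrate and intramolecularly, so that regiochemistry is fixed by the tether and a failure costs little.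

Key step: step 9

Remark 1: the (R,R)-diol 5 is taken to direct the (αS)-chloride in both homologations, the usual sense for C2-symmetric (R,R)-diol boronic esters; were it opposite, the (S,S)-diol would be used.
Remark 2: the enantiomer of Rh2(PTAD)4, dirhodium tetrakis[(1-adamantyl)(phthalimido)acetate], is chosen to give the 3S centre in step 18.

## Route

Step 1
Reactants: 1 methyl 5-bromofuran-3-carboxylate
Product: 2 (5-bromofuran-3-yl)methanol
Conditions: (i-Bu)2AlH, CH2Cl2, −78 → 0 °C
Reagents that add atoms: none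
Why: Aluminium hydride reduction of the ester to the primary alcohol; the bromofuran is inert to the hydride at low temperature.

Step 2
Reactants: 2 (5-bromofuran-3-yl)methanol
Product: 3 [(5-bromofuran-3-yl)methoxy]tri(propan-2-yl)silane
Conditions: i-Pr3SiCl, imidazole, DMF, rt
Reagents that add atoms: chlorotri(propan-2-yl)silane, CC(C)[Si](Cl)(C(C)C)C(C)C
Why: Silylation of a primary alcohol; the bulky silyl ether should survive the organolithium, ZnCl2, alkaline peroxide and KH used later.

Step 3
Reactants: 4 (3,5-dimethoxyphenyl)boronic acid; 5 (1R,2R)-1,2-dicyclohexylethane-1,2-diol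
Product: 6 (4R,5R)-4,5-dicyclohexyl-2-(3,5-dimethoxyphenyl)-1,3,2-dioxaborolane
Conditions: MgSO4, Et2O, rt
Reagents that add atoms: none
Why: Condensation of a boronic acid with a 1,2-diol gives the cyclic boronic ester; the C2-symmetric diol is the controlling element for both carbon centres of the array.

Step 4
Reactants: 6 (4R,5R)-4,5-dicyclohexyl-2-(3,5-dimethoxyphenyl)-1,3,2-dioxaborolane
Product: 8 (4R,5R)-2-[(S)-chloro(3,5-dimethoxyphenyl)methyl]-4,5-dicyclohexyl-1,3,2-dioxaborolane, via lithium dichloromethyl borate 7 (not isolated)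
Conditions: CH2Cl2, n-BuLi, THF, −100 °C; then 6; then ZnCl2, −100 °C → rt
Reagents that add atoms: dichloromethane, ClCCl
Why: Matteson homologation: LiCHCl2 adds to boron and ZnCl2 promotes migration of the aryl group with loss of one chloride; the diol decides which chloride leaves and so sets the new carbon as S.

Step 5
Reactants: 3 [(5-bromofuran-3-yl)methoxy]tri(propan-2-yl)silane; 8 (4R,5R)-2-[(S)-chloro(3,5-dimethoxyphenyl)methyl]-4,5-dicyclohexyl-1,3,2-dioxaborolane
Product: 11 (4R,5R)-4,5-dicyclohexyl-2-[(R)-(3,5-dimethoxyphenyl)(4-{[tri(propan-2-yl)silyl]oxymethyl}furan-2-yl)methyl]-1,3,2-dioxaborolane, via furyllithium 9 (not isolated), via lithium furyl borate 10 (not isolated)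
Conditions: 3, n-BuLi, THF, −78 °C; then 8, −78 °C → rt
Reagents that add atoms: none
Why: Bromine–lithium exchange gives the 2-furyllithium, which adds to boron; 1,2-migration of the furyl group displaces chloride with inversion at carbon. The diaryl centre is thus formed stereospecifically, and no reagent has to choose between the two aryl groups.

Step 6
Reactants: 11 (4R,5R)-4,5-dicyclohexyl-2-[(R)-(3,5-dimethoxyphenyl)(4-{[tri(propan-2-yl)silyl]oxymethyl}furan-2-yl)methyl]-1,3,2-dioxaborolane
Product: 13 (4R,5R)-2-[(1S,2R)-1-chloro-2-(3,5-dimethoxyphenyl)-2-(4-{[tri(propan-2-yl)silyl]oxymethyl}furan-2-yl)ethyl]-4,5-dicyclohexyl-1,3,2-dioxaborolane, via lithium dichloromethyl borate 12 (not isolated)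
Conditions: CH2Cl2, n-BuLi, THF, −100 °C; then 11; then ZnCl2, −100 °C → rt
Reagents that add atoms: dichloromethane, ClCCl
Why: Second Matteson homologation: the diarylmethyl group migrates with retention and the diol again fixes the chloride-bearing carbon as S; the descriptor of the diaryl carbon stays R.

Step 7
Reactants: 13 (4R,5R)-2-[(1S,2R)-1-chloro-2-(3,5-dimethoxyphenyl)-2-(4-{[tri(propan-2-yl)silyl]oxymethyl}furan-2-yl)ethyl]-4,5-dicyclohexyl-1,3,2-dioxaborolane; 14 (4-methoxyphenyl)magnesium bromide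
Product: 17 (1R,2S)-2-(3,5-dimethoxyphenyl)-1-(4-methoxyphenyl)-2-(4-{[tri(propan-2-yl)silyl]oxymethyl}furan-2-yl)ethan-1-ol, via magnesium aryl borate 15 (not isolated), via boronic ester 16 (not isolated)
Conditions: 14, THF, −78 °C → rt; then NaOH, H2O2, THF–H2O, 0 °C
Reagents that add atoms: hydrogen peroxide, OO
Why: The aryl Grignard reagent adds to boron and the aryl group migrates with inversion at carbon; alkaline peroxide then replaces boron by hydroxyl with retention, which should give the (1R,2S) alcohol. The furan and the silyl ether tolerate cold alkaline peroxide, and diol 5 is recovered.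

Step 8
Reactants: 17 (1R,2S)-2-(3,5-dimethoxyphenyl)-1-(4-methoxyphenyl)-2-(4-{[tri(propan-2-yl)silyl]oxymethyl}furan-2-yl)ethan-1-ol; 18 trichloroethene
Product: 21 ethynyl (1R,2S)-2-(3,5-dimethoxyphenyl)-1-(4-methoxyphenyl)-2-(4-{[tri(propan-2-yl)silyl]oxymethyl}furan-2-yl)ethyl ether, via dichlorovinyl ether 19 (not isolated), via lithium acetylide 20 (not isolated)
Conditions: KH, THF, 0 °C; 18, rt; then n-BuLi, −78 → −40 °C; MeOH, −78 °C
Reagents that add atoms: none
Why: The potassium alkoxide adds to dichloroethyne formed in situ from 18 to give the (E)-dichlorovinyl ether; elimination and chlorine–lithium exchange with n-BuLi give the lithium acetylide, which is protonated to the ethynyl ether. The C–O bond of the carbinol carbon is never broken, so both centres are kept; the ether is used at once because it can lose ketene by a retro-ene path on warming.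

Step 9
Reactants: 21 ethynyl (1R,2S)-2-(3,5-dimethoxyphenyl)-1-(4-methoxyphenyl)-2-(4-{[tri(propan-2-yl)silyl]oxymethyl}furan-2-yl)ethyl ether
Product: 22 (2R,3R)-3-(3,5-dimethoxyphenyl)-2-(4-methoxyphenyl)-5-{[tri(propan-2-yl)silyl]oxymethyl}-2,3-dihydro-1-benzofuran-7-ol
Conditions: Ph3PAuNTf2 (3 mol%), CH2Cl2, 0 °C → rt
Reagents that add atoms: none
Why: Monovalent gold binds the electron-rich ynol ether, which is polarised like a ketene oxonium so that its oxygen-bearing carbon is the electrophilic one; furan C2 attacks it in a 5-exo-dig closure that forms C7a′–C3a′ and the dihydrofuran ring and leaves a cyclopropyl gold carbenoid at the former terminal carbon. The carbenoid opens with cleavage of the furan C2–O bond to a dienone carbenoid, the carbonyl oxygen on the former furan C5 attacks the carbenoid carbon to give an oxepine, and 6π-electrocyclisation of the oxepine to the arene oxide forms C7′–C6′ and closes ring B. The arene oxide opens at C6′–O, because the resulting cation is stabilised by O1′ through C7a′, and proton loss gives the 7′-phenol. The closest known reaction type is the gold-catalysed furan–yne phenol synthesis in its variant with alkynyl ether tethers, which gives 7-hydroxy-2,3-dihydrobenzofurans. No stereocentre is formed: C2′ and C3′ lie in the tether, take part in no bond change and should keep their configuration under the neutral conditions, so the trans relation of 22 is that of 21 (the same centre is 2S in 21 and 3R in 22 only because the ranking of its neighbours changes). The step needs attack at the oxygen-bearing alkyne carbon, secured by the polarisation and the five-membered tether; the hydroxyl at C7′ and not C6′, which is inherent in the oxepine route and the direction of arene oxide opening; and cyclisation faster than hydration or thermal loss of the ynol ether, secured by dry conditions, low temperature and the intramolecular nucleophile.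

Step 10
Reactants: 22 (2R,3R)-3-(3,5-dimethoxyphenyl)-2-(4-methoxyphenyl)-5-{[tri(propan-2-yl)silyl]oxymethyl}-2,3-dihydro-1-benzofuran-7-ol
Product: 23 {[(2R,3R)-3-(3,5-dimethoxyphenyl)-7-methoxy-2-(4-methoxyphenyl)-2,3-dihydro-1-benzofuran-5-yl]methoxy}tri(propan-2-yl)silane
Conditions: MeI, K2CO3, acetone, 50 °C
Reagents that add atoms: iodomethane, CI
Why: Williamson methylation of the only free phenol; the mild base does not touch the benzylic centres.

Step 11
Reactants: 23 {[(2R,3R)-3-(3,5-dimethoxyphenyl)-7-methoxy-2-(4-methoxyphenyl)-2,3-dihydro-1-benzofuran-5-yl]methoxy}tri(propan-2-yl)silane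
Product: 24 [(2R,3R)-3-(3,5-dimethoxyphenyl)-7-methoxy-2-(4-methoxyphenyl)-2,3-dihydro-1-benzofuran-5-yl]methanol
Conditions: n-Bu4NF, THF, 0 °C → rt
Reagents that add atoms: none
Why: Fluoride cleaves the Si–O bond of the primary silyl ether and leaves the aryl methyl ethers and the ring untouched.

Step 12
Reactants: 24 [(2R,3R)-3-(3,5-dimethoxyphenyl)-7-methoxy-2-(4-methoxyphenyl)-2,3-dihydro-1-benzofuran-5-yl]methanol
Product: 25 (2R,3R)-3-(3,5-dimethoxyphenyl)-7-methoxy-2-(4-methoxyphenyl)-2,3-dihydro-1-benzofuran-5-carbaldehyde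
Conditions: MnO2, CH2Cl2, rt
Reagents that add atoms: none
Why: MnO2 oxidises the benzylic alcohol to the aldehyde without over-oxidation; this carbon becomes C3.

Step 13
Reactants: 26 5-methoxybenzene-1,3-diol
Product: 27 2-iodo-5-methoxybenzene-1,3-diol
Conditions: I2, NaHCO3, H2O–THF, 0 °C
Reagents that add atoms: iodine, II
Why: Electrophilic iodination of the resorcinol under hydrogencarbonate should go to the carbon between the two hydroxyls, as for resorcinol itself, giving the symmetric iodide.

Step 14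
Reactants: 27 2-iodo-5-methoxybenzene-1,3-diol; 28 1-(chloromethyl)-4-methoxybenzene
Product: 29 2-iodo-5-methoxy-1,3-bis[(4-methoxyphenyl)methoxy]benzene
Conditions: 28 (2.2 equiv), K2CO3, n-Bu4NI (cat.), DMF, 50 °C
Reagents that add atoms: none
Why: Double Williamson etherification; the CH2 and aryl group of one of the two equivalent ethers later become C2 and its 4-methoxyphenyl group.

Step 15
Reactants: 29 2-iodo-5-methoxy-1,3-bis[(4-methoxyphenyl)methoxy]benzene; 25 (2R,3R)-3-(3,5-dimethoxyphenyl)-7-methoxy-2-(4-methoxyphenyl)-2,3-dihydro-1-benzofuran-5-carbaldehyde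
Product: 31 {2,6-bis[(4-methoxyphenyl)methoxy]-4-methoxyphenyl}[(2R,3R)-3-(3,5-dimethoxyphenyl)-7-methoxy-2-(4-methoxyphenyl)-2,3-dihydro-1-benzofuran-5-yl]methanol, via arylmagnesium chloride 30 (not isolated)
Conditions: 29, i-PrMgCl·LiCl, THF, −20 °C; then 25, −20 °C → rt
Reagents that add atoms: none
Why: Iodine–magnesium exchange followed by 1,2-addition to the aldehyde forms C3–C3a at a defined ring A position; the new carbinol centre is formed as both epimers and is removed in the next step.

Step 16
Reactants: 31 {2,6-bis[(4-methoxyphenyl)methoxy]-4-methoxyphenyl}[(2R,3R)-3-(3,5-dimethoxyphenyl)-7-methoxy-2-(4-methoxyphenyl)-2,3-dihydro-1-benzofuran-5-yl]methanol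
Product: 32 {2,6-bis[(4-methoxyphenyl)methoxy]-4-methoxyphenyl}[(2R,3R)-3-(3,5-dimethoxyphenyl)-7-methoxy-2-(4-methoxyphenyl)-2,3-dihydro-1-benzofuran-5-yl]methanone
Conditions: Dess–Martin periodinane, NaHCO3, CH2Cl2, rt
Reagents that add atoms: none
Why: Buffered Dess–Martin oxidation of the hindered diaryl carbinol to the ketone; benzyl-type ethers and the dihydrobenzofuran are stable to it.

Step 17
Reactants: 32 {2,6-bis[(4-methoxyphenyl)methoxy]-4-methoxyphenyl}[(2R,3R)-3-(3,5-dimethoxyphenyl)-7-methoxy-2-(4-methoxyphenyl)-2,3-dihydro-1-benzofuran-5-yl]methanone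
Product: 33 hydrazone of ketone 32 (E/Z mixture)
Conditions: N2H4·H2O, AcOH, n-BuOH, 110 °C
Reagents that add atoms: hydrazine, NN
Why: Condensation to the N-unsubstituted hydrazone; forcing conditions are chosen because the carbonyl is flanked by two ortho alkoxy groups.

Step 18
Reactants: 33 hydrazone of ketone 32
Product: 35 (2R,3S)-3-[(2R,3R)-3-(3,5-dimethoxyphenyl)-7-methoxy-2-(4-methoxyphenyl)-2,3-dihydro-1-benzofuran-5-yl]-6-methoxy-2-(4-methoxyphenyl)-4-[(4-methoxyphenyl)methoxy]-2,3-dihydro-1-benzofuran, via diazo compound 34 (not isolated)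
Conditions: MnO2, CH2Cl2, 0 °C; filter; Rh2(PTAD)4 (1 mol%, the enantiomer that delivers the 3S centre), CH2Cl2, 0 °C → rt
Reagents that add atoms: none
Why: MnO2 dehydrogenates the hydrazone to the diaryldiazomethane, and the chiral dirhodium carboxylate turns it into a donor/donor carbenoid that inserts into the adjacent O–CH2–aryl C–H bond, closing the dihydrofuran ring (intramolecular carbenoid C–H insertion). The catalyst should set C3 independently of the remote centres, and the 2,3-cis isomer is expected as the kinetic product of this insertion; the two ether groups are equivalent, so there is no regiochemical choice.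

Step 19
Reactants: 35 (2R,3S)-3-[(2R,3R)-3-(3,5-dimethoxyphenyl)-7-methoxy-2-(4-methoxyphenyl)-2,3-dihydro-1-benzofuran-5-yl]-6-methoxy-2-(4-methoxyphenyl)-4-[(4-methoxyphenyl)methoxy]-2,3-dihydro-1-benzofuran
Product: 36 (2S,3S)-3-[(2R,3R)-3-(3,5-dimethoxyphenyl)-7-methoxy-2-(4-methoxyphenyl)-2,3-dihydro-1-benzofuran-5-yl]-6-methoxy-2-(4-methoxyphenyl)-2,3-dihydro-1-benzofuran-4-ol
Conditions: CF3CO2H, C6HMe5, CH2Cl2, 0 °C → rt
Reagents that add atoms: none
Why: Acid cleaves the remaining 4-methoxybenzyl ether (the cation is trapped by pentamethylbenzene) and reversibly ionises the C2–O bond through the 4-methoxybenzylic cation; reclosure should give the more stable 2,3-trans isomer while C3, which cannot ionise, is kept. Dihydrobenzofuran 2 is already trans and returns to itself, and the temperature is kept low to avoid loss of H3 from the open cation.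

Step 20
Reactants: 36 (2S,3S)-3-[(2R,3R)-3-(3,5-dimethoxyphenyl)-7-methoxy-2-(4-methoxyphenyl)-2,3-dihydro-1-benzofuran-5-yl]-6-methoxy-2-(4-methoxyphenyl)-2,3-dihydro-1-benzofuran-4-ol
Product: 37 (2S,3S)-3-[(2R,3R)-3-(3,5-dimethoxyphenyl)-7-methoxy-2-(4-methoxyphenyl)-2,3-dihydro-1-benzofuran-5-yl]-6-methoxy-2-(4-methoxyphenyl)-2,3-dihydro-1-benzofuran-4-yl trifluoromethanesulfonate
Conditions: Tf2O, pyridine, CH2Cl2, 0 °C
Reagents that add atoms: trifluoromethanesulfonic anhydride, O=S(=O)(OS(=O)(=O)C(F)(F)F)C(F)(F)F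
Why: Sulfonylation of the only free phenol turns the C4 oxygen into a leaving group for cross-coupling.

Step 21
Reactants: 37 (2S,3S)-3-[(2R,3R)-3-(3,5-dimethoxyphenyl)-7-methoxy-2-(4-methoxyphenyl)-2,3-dihydro-1-benzofuran-5-yl]-6-methoxy-2-(4-methoxyphenyl)-2,3-dihydro-1-benzofuran-4-yl trifluoromethanesulfonate; 38 1-ethynyl-4-methoxybenzene
Product: 39 (2S,3S)-3-[(2R,3R)-3-(3,5-dimethoxyphenyl)-7-methoxy-2-(4-methoxyphenyl)-2,3-dihydro-1-benzofuran-5-yl]-6-methoxy-2-(4-methoxyphenyl)-4-[(4-methoxyphenyl)ethynyl]-2,3-dihydro-1-benzofuran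
Conditions: PdCl2(PPh3)2 (5 mol%), CuI (10 mol%), n-Bu4NI, Et3N–DMF, 70 °C
Reagents that add atoms: none
Why: Sonogashira coupling of the aryl triflate with the terminal alkyne forms the C4–C(sp) bond; the stereocentres are not involved.

Step 22
Reactants: 39 (2S,3S)-3-[(2R,3R)-3-(3,5-dimethoxyphenyl)-7-methoxy-2-(4-methoxyphenyl)-2,3-dihydro-1-benzofuran-5-yl]-6-methoxy-2-(4-methoxyphenyl)-4-[(4-methoxyphenyl)ethynyl]-2,3-dihydro-1-benzofuran
Product: 40 (2S,3S)-3-[(2R,3R)-3-(3,5-dihydroxyphenyl)-7-hydroxy-2-(4-hydroxyphenyl)-2,3-dihydro-1-benzofuran-5-yl]-2-(4-hydroxyphenyl)-4-[(4-hydroxyphenyl)ethynyl]-2,3-dihydro-1-benzofuran-6-ol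
Conditions: BBr3, CH2Cl2, −78 → 0 °C; then MeOH, H2O
Reagents that add atoms: none
Why: Lewis-acid cleavage of all seven aryl methyl ethers; it is done while the alkyne and not the Z-alkene is present, and any reversible C2–O opening returns to the trans rings.

Step 23
Reactants: 40 (2S,3S)-3-[(2R,3R)-3-(3,5-dihydroxyphenyl)-7-hydroxy-2-(4-hydroxyphenyl)-2,3-dihydro-1-benzofuran-5-yl]-2-(4-hydroxyphenyl)-4-[(4-hydroxyphenyl)ethynyl]-2,3-dihydro-1-benzofuran-6-ol
Product: 41 (2S,3S)-3-[(2R,3R)-3-(3,5-dihydroxyphenyl)-7-hydroxy-2-(4-hydroxyphenyl)-2,3-dihydro-1-benzofuran-5-yl]-2-(4-hydroxyphenyl)-4-[(Z)-2-(4-hydroxyphenyl)ethenyl]-2,3-dihydro-1-benzofuran-6-ol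
Conditions: H2 (1 atm), Pd/CaCO3 poisoned with Pb(OAc)2 (Lindlar catalyst), quinoline, EtOAc–MeOH, rt, dark
Reagents that add atoms: none
Why: Lindlar semi-hydrogenation adds one equivalent of hydrogen syn across the diarylalkyne and should give the Z-alkene; the reaction is stopped after one equivalent and the product is kept from light and acid.

## Compound list

1 | methyl 5-bromofuran-3-carboxylate | COC(=O)c1coc(Br)c1 | starting material
2 | (5-bromofuran-3-yl)methanol | OCc1coc(Br)c1 | intermediate
3 | [(5-bromofuran-3-yl)methoxy]tri(propan-2-yl)silane | CC(C)[Si](OCc1coc(Br)c1)(C(C)C)C(C)C | intermediate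
4 | (3,5-dimethoxyphenyl)boronic acid | COc1cc(cc(OC)c1)B(O)O | starting material
5 | (1R,2R)-1,2-dicyclohexylethane-1,2-diol | O[C@H](C1CCCCC1)[C@H](O)C1CCCCC1 | starting material
6 | (4R,5R)-4,5-dicyclohexyl-2-(3,5-dimethoxyphenyl)-1,3,2-dioxaborolane | COc1cc(cc(OC)c1)B1O[C@H](C2CCCCC2)[C@@H](C2CCCCC2)O1 | intermediate
7 | lithium dichloromethyl borate from 6 | [Li+].COc1cc(cc(OC)c1)[B-]1(C(Cl)Cl)O[C@H](C2CCCCC2)[C@@H](C2CCCCC2)O1 | intermediate (not isolated)
8 | (4R,5R)-2-[(S)-chloro(3,5-dimethoxyphenyl)methyl]-4,5-dicyclohexyl-1,3,2-dioxaborolane | COc1cc(cc(OC)c1)[C@@H](Cl)B1O[C@H](C2CCCCC2)[C@@H](C2CCCCC2)O1 | intermediate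
9 | (4-{[tri(propan-2-yl)silyl]oxymethyl}furan-2-yl)lithium | [Li]c1cc(CO[Si](C(C)C)(C(C)C)C(C)C)co1 | intermediate (not isolated)
10 | lithium furyl borate from 8 and 9 | [Li+].COc1cc(cc(OC)c1)[C@@H](Cl)[B-]1(c2cc(CO[Si](C(C)C)(C(C)C)C(C)C)co2)O[C@H](C2CCCCC2)[C@@H](C2CCCCC2)O1 | intermediate (not isolated)
11 | (4R,5R)-4,5-dicyclohexyl-2-[(R)-(3,5-dimethoxyphenyl)(4-{[tri(propan-2-yl)silyl]oxymethyl}furan-2-yl)methyl]-1,3,2-dioxaborolane | COc1cc(cc(OC)c1)[C@H](c1cc(CO[Si](C(C)C)(C(C)C)C(C)C)co1)B1O[C@H](C2CCCCC2)[C@@H](C2CCCCC2)O1 | intermediate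
12 | lithium dichloromethyl borate from 11 | [Li+].COc1cc(cc(OC)c1)[C@H](c1cc(CO[Si](C(C)C)(C(C)C)C(C)C)co1)[B-]1(C(Cl)Cl)O[C@H](C2CCCCC2)[C@@H](C2CCCCC2)O1 | intermediate (not isolated)
13 | (4R,5R)-2-[(1S,2R)-1-chloro-2-(3,5-dimethoxyphenyl)-2-(4-{[tri(propan-2-yl)silyl]oxymethyl}furan-2-yl)ethyl]-4,5-dicyclohexyl-1,3,2-dioxaborolane | COc1cc(cc(OC)c1)[C@H](c1cc(CO[Si](C(C)C)(C(C)C)C(C)C)co1)[C@@H](Cl)B1O[C@H](C2CCCCC2)[C@@H](C2CCCCC2)O1 | intermediate
14 | (4-methoxyphenyl)magnesium bromide | COc1ccc([Mg]Br)cc1 | starting material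
15 | bromomagnesium aryl borate from 13 and 14 | COc1cc(cc(OC)c1)[C@H](c1cc(CO[Si](C(C)C)(C(C)C)C(C)C)co1)[C@@H](Cl)[B-]1(c2ccc(OC)cc2)O[C@H](C2CCCCC2)[C@@H](C2CCCCC2)O1.[Mg+]Br | intermediate (not isolated)
16 | (4R,5R)-4,5-dicyclohexyl-2-[(1R,2R)-2-(3,5-dimethoxyphenyl)-1-(4-methoxyphenyl)-2-(4-{[tri(propan-2-yl)silyl]oxymethyl}furan-2-yl)ethyl]-1,3,2-dioxaborolane | COc1cc(cc(OC)c1)[C@H](c1cc(CO[Si](C(C)C)(C(C)C)C(C)C)co1)[C@H](c1ccc(OC)cc1)B1O[C@H](C2CCCCC2)[C@@H](C2CCCCC2)O1 | intermediate (not isolated)
17 | (1R,2S)-2-(3,5-dimethoxyphenyl)-1-(4-methoxyphenyl)-2-(4-{[tri(propan-2-yl)silyl]oxymethyl}furan-2-yl)ethan-1-ol | O[C@@H](c1ccc(OC)cc1)[C@H](c1cc(OC)cc(OC)c1)c1cc(CO[Si](C(C)C)(C(C)C)C(C)C)co1 | intermediate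
18 | trichloroethene | ClC=C(Cl)Cl | starting material
19 | (E)-1,2-dichloroethenyl ether of 17 | Cl/C=C(Cl)\O[C@@H](c1ccc(OC)cc1)[C@H](c1cc(OC)cc(OC)c1)c1cc(CO[Si](C(C)C)(C(C)C)C(C)C)co1 | intermediate (not isolated)
20 | lithium acetylide of 21 | [Li]C#CO[C@@H](c1ccc(OC)cc1)[C@H](c1cc(OC)cc(OC)c1)c1cc(CO[Si](C(C)C)(C(C)C)C(C)C)co1 | intermediate (not isolated)
21 | ethynyl (1R,2S)-2-(3,5-dimethoxyphenyl)-1-(4-methoxyphenyl)-2-(4-{[tri(propan-2-yl)silyl]oxymethyl}furan-2-yl)ethyl ether | C#CO[C@@H](c1ccc(OC)cc1)[C@H](c1cc(OC)cc(OC)c1)c1cc(CO[Si](C(C)C)(C(C)C)C(C)C)co1 | intermediate (key-step precursor)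
22 | (2R,3R)-3-(3,5-dimethoxyphenyl)-2-(4-methoxyphenyl)-5-{[tri(propan-2-yl)silyl]oxymethyl}-2,3-dihydro-1-benzofuran-7-ol | CC(C)[Si](OCc1cc(O)c2c(c1)[C@@H](c1cc(OC)cc(OC)c1)[C@H](c1ccc(OC)cc1)O2)(C(C)C)C(C)C | intermediate (key-step product)
23 | {[(2R,3R)-3-(3,5-dimethoxyphenyl)-7-methoxy-2-(4-methoxyphenyl)-2,3-dihydro-1-benzofuran-5-yl]methoxy}tri(propan-2-yl)silane | CC(C)[Si](OCc1cc(OC)c2c(c1)[C@@H](c1cc(OC)cc(OC)c1)[C@H](c1ccc(OC)cc1)O2)(C(C)C)C(C)C | intermediate
24 | [(2R,3R)-3-(3,5-dimethoxyphenyl)-7-methoxy-2-(4-methoxyphenyl)-2,3-dihydro-1-benzofuran-5-yl]methanol | OCc1cc(OC)c2c(c1)[C@@H](c1cc(OC)cc(OC)c1)[C@H](c1ccc(OC)cc1)O2 | intermediate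
25 | (2R,3R)-3-(3,5-dimethoxyphenyl)-7-methoxy-2-(4-methoxyphenyl)-2,3-dihydro-1-benzofuran-5-carbaldehyde | O=Cc1cc(OC)c2c(c1)[C@@H](c1cc(OC)cc(OC)c1)[C@H](c1ccc(OC)cc1)O2 | intermediate
26 | 5-methoxybenzene-1,3-diol | COc1cc(O)cc(O)c1 | starting material
27 | 2-iodo-5-methoxybenzene-1,3-diol | COc1cc(O)c(I)c(O)c1 | intermediate
28 | 1-(chloromethyl)-4-methoxybenzene | COc1ccc(CCl)cc1 | starting material
29 | 2-iodo-5-methoxy-1,3-bis[(4-methoxyphenyl)methoxy]benzene | COc1ccc(COc2cc(OC)cc(OCc3ccc(OC)cc3)c2I)cc1 | intermediate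
30 | {4-methoxy-2,6-bis[(4-methoxyphenyl)methoxy]phenyl}magnesium chloride | COc1ccc(COc2cc(OC)cc(OCc3ccc(OC)cc3)c2[Mg]Cl)cc1 | intermediate (not isolated)
31 | diaryl carbinol from 25 and 30 (both carbinol epimers) | COc1ccc(COc2cc(OC)cc(OCc3ccc(OC)cc3)c2C(O)c2cc(OC)c3c(c2)[C@@H](c2cc(OC)cc(OC)c2)[C@H](c2ccc(OC)cc2)O3)cc1 | intermediate
32 | diaryl ketone from 31 | COc1ccc(COc2cc(OC)cc(OCc3ccc(OC)cc3)c2C(=O)c2cc(OC)c3c(c2)[C@@H](c2cc(OC)cc(OC)c2)[C@H](c2ccc(OC)cc2)O3)cc1 | intermediate
33 | hydrazone of 32 (E/Z mixture) | COc1ccc(COc2cc(OC)cc(OCc3ccc(OC)cc3)c2C(=NN)c2cc(OC)c3c(c2)[C@@H](c2cc(OC)cc(OC)c2)[C@H](c2ccc(OC)cc2)O3)cc1 | intermediate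
34 | diaryldiazomethane from 33 | COc1ccc(COc2cc(OC)cc(OCc3ccc(OC)cc3)c2C(=[N+]=[N-])c2cc(OC)c3c(c2)[C@@H](c2cc(OC)cc(OC)c2)[C@H](c2ccc(OC)cc2)O3)cc1 | intermediate (not isolated)
35 | (2R,3S)-3-[(2R,3R)-3-(3,5-dimethoxyphenyl)-7-methoxy-2-(4-methoxyphenyl)-2,3-dihydro-1-benzofuran-5-yl]-6-methoxy-2-(4-methoxyphenyl)-4-[(4-methoxyphenyl)methoxy]-2,3-dihydro-1-benzofuran | COc1ccc(COc2cc(OC)cc3c2[C@H](c2cc(OC)c4c(c2)[C@@H](c2cc(OC)cc(OC)c2)[C@H](c2ccc(OC)cc2)O4)[C@H](c2ccc(OC)cc2)O3)cc1 | intermediate
36 | (2S,3S)-3-[(2R,3R)-3-(3,5-dimethoxyphenyl)-7-methoxy-2-(4-methoxyphenyl)-2,3-dihydro-1-benzofuran-5-yl]-6-methoxy-2-(4-methoxyphenyl)-2,3-dihydro-1-benzofuran-4-ol | Oc1cc(OC)cc2c1[C@H](c1cc(OC)c3c(c1)[C@@H](c1cc(OC)cc(OC)c1)[C@H](c1ccc(OC)cc1)O3)[C@@H](c1ccc(OC)cc1)O2 | intermediate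
37 | triflate of 36 | O=S(=O)(Oc1cc(OC)cc2c1[C@H](c1cc(OC)c3c(c1)[C@@H](c1cc(OC)cc(OC)c1)[C@H](c1ccc(OC)cc1)O3)[C@@H](c1ccc(OC)cc1)O2)C(F)(F)F | intermediate
38 | 1-ethynyl-4-methoxybenzene | C#Cc1ccc(OC)cc1 | starting material
39 | heptamethyl ether of 40 | COc1ccc(C#Cc2cc(OC)cc3c2[C@H](c2cc(OC)c4c(c2)[C@@H](c2cc(OC)cc(OC)c2)[C@H](c2ccc(OC)cc2)O4)[C@@H](c2ccc(OC)cc2)O3)cc1 | intermediate
40 | (2S,3S)-3-[(2R,3R)-3-(3,5-dihydroxyphenyl)-7-hydroxy-2-(4-hydroxyphenyl)-2,3-dihydro-1-benzofuran-5-yl]-2-(4-hydroxyphenyl)-4-[(4-hydroxyphenyl)ethynyl]-2,3-dihydro-1-benzofuran-6-ol | Oc1ccc(C#Cc2cc(O)cc3c2[C@H](c2cc(O)c4c(c2)[C@@H](c2cc(O)cc(O)c2)[C@H](c2ccc(O)cc2)O4)[C@@H](c2ccc(O)cc2)O3)cc1 | intermediate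
41 | (2S,3S)-3-[(2R,3R)-3-(3,5-dihydroxyphenyl)-7-hydroxy-2-(4-hydroxyphenyl)-2,3-dihydro-1-benzofuran-5-yl]-2-(4-hydroxyphenyl)-4-[(Z)-2-(4-hydroxyphenyl)ethenyl]-2,3-dihydro-1-benzofuran-6-ol | Oc1ccc(/C=C\c2cc(O)cc3c2[C@H](c2cc(O)c4c(c2)[C@@H](c2cc(O)cc(O)c2)[C@H](c2ccc(O)cc2)O4)[C@@H](c2ccc(O)cc2)O3)cc1 | target

## Step count and least certain steps

Total: 23 steps. Longest linear sequence: 19 steps (from 4 through steps 3–12 and 15–23; the same length from 1).

**Step 9 (key step).** The terminal ynol ether may be lost before it cyclises, by hydration on the gold catalyst, by retro-ene loss of ketene or by a sigmatropic shift onto the 4-methoxyphenyl ring. The cyclopropyl carbenoid may also be diverted into oligomers, because the furan has no substituent at its free α-position to assist ring opening. The fallback gives up the de novo formation of ring B and brings it in as a preformed arene. It sets out from the chloro boronic ester 8, which is treated with the aryllithium made from {[3-bromo-5-methoxy-4-(methoxymethoxy)phenyl]methoxy}tri(propan-2-yl)silane F1 to give, with inversion, the diarylmethyl boronic ester F2. Homologation with LiCHCl2 and ZnCl2 gives the chloro boronic ester F3, aryl transfer from 14 gives the triaryl boronic ester F4, and alkaline peroxide gives the (1R,2R) alcohol F5. HCl in methanol then removes the methoxymethyl and silyl groups and closes the C2′–O bond through the 4-methoxybenzylic cation to the trans ring under control of C3′. The sequence comes back to the route at 24.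

**Step 5.** The benzylic α-chloro boronic ester 8 can epimerise through chloride exchange before the furyl group migrates, and the furyllithium can attack at chlorine or oxygen; either process erodes the diaryl centre, which cannot be corrected later. The fallback leaves boron chemistry. It sets out from 3, which is coupled with the ketone 2-(3,5-dimethoxyphenyl)-1-(4-methoxyphenyl)ethan-1-one F6 (from anisole by Friedel–Crafts acylation) by α-arylation with Pd(OAc)2, P(t-Bu)3 and NaOt-Bu to give the racemic triaryl ketone F7. Transfer hydrogenation with RuCl(p-cymene)[(R,R)-TsDPEN] in HCO2H–Et3N should fix the carbinol carbon as R, but the ratio at the neighbouring carbon is not predictable, so 17 is separated from its (1R,2R) epimer F8 by chromatography and F8 is returned to F7 by Dess–Martin oxidation. The sequence comes back at 17.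

**Step 18 (with step 17).** Hydrazone formation may stall at the di-ortho-substituted ketone, the electron-rich diazo compound may dimerise to the azine, and the hindered carbenoid may show poor face selectivity. The fallback gives up catalyst control and uses separation. It sets out from ketone 32, to which 4-methoxybenzylmagnesium chloride is added to give the tertiary alcohol F9. CF3CO2H with pentamethylbenzene then dehydrates F9, removes both benzyl-type ethers and closes the ring by Markovnikov addition of the phenol, giving the trans ring as 36 together with its (2R,3R) isomer F10. The two are diastereomers because of the fixed C2′ and C3′ centres and are separated by chromatography. The sequence comes back at 36.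

**Step 22.** Hydrogen bromide or the boron halide may add across the electron-rich diarylalkyne, and the opened C2 cations may recombine by Friedel–Crafts paths instead of reclosing. The fallback changes the order of events. It sets out from triflate 37, whose six methyl ethers are cleaved first with BBr3 (the triflate is stable) to give the hexahydroxy triflate F11, which is then coupled with 4-ethynylphenol under the conditions of step 21. The sequence comes back at 40.

## Further compounds

F1 | step 9 | {[3-bromo-5-methoxy-4-(methoxymethoxy)phenyl]methoxy}tri(propan-2-yl)silane | COCOc1c(Br)cc(CO[Si](C(C)C)(C(C)C)C(C)C)cc1OC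
F2 | step 9 | (4R,5R)-4,5-dicyclohexyl-2-[(R)-(3,5-dimethoxyphenyl){3-methoxy-2-(methoxymethoxy)-5-{[tri(propan-2-yl)silyl]oxymethyl}phenyl}methyl]-1,3,2-dioxaborolane | COc1cc(cc(OC)c1)[C@H](c1cc(CO[Si](C(C)C)(C(C)C)C(C)C)cc(OC)c1OCOC)B1O[C@H](C2CCCCC2)[C@@H](C2CCCCC2)O1
F3 | step 9 | (4R,5R)-2-[(1S,2R)-1-chloro-2-(3,5-dimethoxyphenyl)-2-{3-methoxy-2-(methoxymethoxy)-5-{[tri(propan-2-yl)silyl]oxymethyl}phenyl}ethyl]-4,5-dicyclohexyl-1,3,2-dioxaborolane | COc1cc(cc(OC)c1)[C@H](c1cc(CO[Si](C(C)C)(C(C)C)C(C)C)cc(OC)c1OCOC)[C@@H](Cl)B1O[C@H](C2CCCCC2)[C@@H](C2CCCCC2)O1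
F4 | step 9 | (4R,5R)-4,5-dicyclohexyl-2-[(1R,2R)-2-(3,5-dimethoxyphenyl)-2-{3-methoxy-2-(methoxymethoxy)-5-{[tri(propan-2-yl)silyl]oxymethyl}phenyl}-1-(4-methoxyphenyl)ethyl]-1,3,2-dioxaborolane | COc1cc(cc(OC)c1)[C@H](c1cc(CO[Si](C(C)C)(C(C)C)C(C)C)cc(OC)c1OCOC)[C@H](c1ccc(OC)cc1)B1O[C@H](C2CCCCC2)[C@@H](C2CCCCC2)O1
F5 | step 9 | (1R,2R)-2-(3,5-dimethoxyphenyl)-2-{3-methoxy-2-(methoxymethoxy)-5-{[tri(propan-2-yl)silyl]oxymethyl}phenyl}-1-(4-methoxyphenyl)ethan-1-ol | O[C@@H](c1ccc(OC)cc1)[C@H](c1cc(OC)cc(OC)c1)c1cc(CO[Si](C(C)C)(C(C)C)C(C)C)cc(OC)c1OCOC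
F6 | step 5 | 2-(3,5-dimethoxyphenyl)-1-(4-methoxyphenyl)ethan-1-one | COc1ccc(cc1)C(=O)Cc1cc(OC)cc(OC)c1
F7 | step 5 | 2-(3,5-dimethoxyphenyl)-1-(4-methoxyphenyl)-2-(4-{[tri(propan-2-yl)silyl]oxymethyl}furan-2-yl)ethan-1-one (racemic) | COc1ccc(cc1)C(=O)C(c1cc(OC)cc(OC)c1)c1cc(CO[Si](C(C)C)(C(C)C)C(C)C)co1
F8 | step 5 | (1R,2R)-2-(3,5-dimethoxyphenyl)-1-(4-methoxyphenyl)-2-(4-{[tri(propan-2-yl)silyl]oxymethyl}furan-2-yl)ethan-1-ol | O[C@@H](c1ccc(OC)cc1)[C@@H](c1cc(OC)cc(OC)c1)c1cc(CO[Si](C(C)C)(C(C)C)C(C)C)co1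
F9 | step 18 | 1-{2,6-bis[(4-methoxyphenyl)methoxy]-4-methoxyphenyl}-1-[(2R,3R)-3-(3,5-dimethoxyphenyl)-7-methoxy-2-(4-methoxyphenyl)-2,3-dihydro-1-benzofuran-5-yl]-2-(4-methoxyphenyl)ethan-1-ol (both carbinol epimers) | COc1ccc(COc2cc(OC)cc(OCc3ccc(OC)cc3)c2C(O)(Cc2ccc(OC)cc2)c2cc(OC)c3c(c2)[C@@H](c2cc(OC)cc(OC)c2)[C@H](c2ccc(OC)cc2)O3)cc1
F10 | step 18 | (2R,3R)-3-[(2R,3R)-3-(3,5-dimethoxyphenyl)-7-methoxy-2-(4-methoxyphenyl)-2,3-dihydro-1-benzofuran-5-yl]-6-methoxy-2-(4-methoxyphenyl)-2,3-dihydro-1-benzofuran-4-ol | Oc1cc(OC)cc2c1[C@@H](c1cc(OC)c3c(c1)[C@@H](c1cc(OC)cc(OC)c1)[C@H](c1ccc(OC)cc1)O3)[C@H](c1ccc(OC)cc1)O2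
F11 | step 22 | (2S,3S)-3-[(2R,3R)-3-(3,5-dihydroxyphenyl)-7-hydroxy-2-(4-hydroxyphenyl)-2,3-dihydro-1-benzofuran-5-yl]-6-hydroxy-2-(4-hydroxyphenyl)-2,3-dihydro-1-benzofuran-4-yl trifluoromethanesulfonate | O=S(=O)(Oc1cc(O)cc2c1[C@H](c1cc(O)c3c(c1)[C@@H](c1cc(O)cc(O)c1)[C@H](c1ccc(O)cc1)O3)[C@@H](c1ccc(O)cc1)O2)C(F)(F)F
A1 | alternative 1 | 2-[(1R,2R)-2-(3,5-dimethoxyphenyl)-2-[5-(1,3-dioxolan-2-yl)-3-methoxy-2-(methoxymethoxy)phenyl]-1-(4-methoxyphenyl)ethyl]-4,4,5,5-tetramethyl-1,3,2-dioxaborolane | COCOc1c(OC)cc(C2OCCO2)cc1[C@@H](c1cc(OC)cc(OC)c1)[C@@H](B1OC(C)(C)C(C)(C)O1)c1ccc(OC)cc1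
A2 | alternative 1 | 2-[3-bromo-5-methoxy-4-(methoxymethoxy)phenyl]-1,3-dioxolane | COCOc1c(OC)cc(C2OCCO2)cc1Br
A3 | alternative 1 | 2-[(E)-2-(3,5-dimethoxyphenyl)ethenyl]-4,4,5,5-tetramethyl-1,3,2-dioxaborolane | COc1cc(/C=C/B2OC(C)(C)C(C)(C)O2)cc(OC)c1
A4 | alternative 1 | (4-methoxyphenyl)lithium | [Li]c1ccc(OC)cc1
A5 | alternative 2 | methyl (2S,3S)-4-(benzyloxy)-6-methoxy-2-[4-(2,2-dimethylpropanoyloxy)phenyl]-2,3-dihydro-1-benzofuran-3-carboxylate | c1ccccc1COc1cc(OC)cc2c1[C@H](C(=O)OC)[C@@H](c1ccc(OC(=O)C(C)(C)C)cc1)O2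
A6 | alternative 2 | (2S)-5-(benzyloxy)-7-methoxy-2-[4-(2,2-dimethylpropanoyloxy)phenyl]-2,3-dihydro-4H-chromen-4-one | O=C1C[C@@H](c2ccc(OC(=O)C(C)(C)C)cc2)Oc2cc(OC)cc(OCc3ccccc3)c21
A7 | alternative 3 | (2S,3S)-3-[(2R,3R)-3-(3,5-dimethoxyphenyl)-7-methoxy-2-(4-methoxyphenyl)-2,3-dihydro-1-benzofuran-5-yl]-6-ethoxy-2-(4-methoxyphenyl)-4-[(Z)-2-(4-methoxyphenyl)ethenyl]-2,3-dihydro-1-benzofuran | COc1ccc(/C=C\c2cc(OCC)cc3c2[C@H](c2cc(OC)c4c(c2)[C@@H](c2cc(OC)cc(OC)c2)[C@H](c2ccc(OC)cc2)O4)[C@@H](c2ccc(OC)cc2)O3)cc1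
A8 | alternative 3 | ethynyl ether of (1S,2S,5Z)-2-[(2R,3R)-3-(3,5-dimethoxyphenyl)-7-methoxy-2-(4-methoxyphenyl)-2,3-dihydro-1-benzofuran-5-yl]-1,6-bis(4-methoxyphenyl)hex-5-en-3-yn-1-ol | C#CO[C@H](c1ccc(OC)cc1)[C@@H](c1cc(OC)c2c(c1)[C@@H](c1cc(OC)cc(OC)c1)[C@H](c1ccc(OC)cc1)O2)C#C/C=C\c1ccc(OC)cc1
A9 | alternative 3 | ethoxyethyne | C#COCC
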